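The numbers in the tables were computed for substances that don't exist; the scatter is artificial.

If one partner goes into each product formed, as I assumed, the sum of the two product peaks also tells how much partner has been used. Violet and amber each held 0.020 M of each substrate against 0.080 M of partner, so the substrates together were the limiting reagent. The partner charge over both substrate charges came to 2.00, and I called this ratio the partner cover. The share of c partner left is then one minus the reacted share divided by the cover.

in all of them: left-handed substrate 0.020 M; right-handed substrate 0.020 M; free catalyst 0.70 mM

| charge | partner | precatalyst | remark | time |
|---|---|---|---|---|
| violet | 0.080 M (fed, over 1.5 min) | 1 mM | the very flask that is asked about, followed so far |  |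
| amber | 0.080 M (fed, over 1.5 min) | 1.5 mM | run made earlier |  |
| flask | 0.0800 M (fed, over 1.5 min) | 1.0 mM |  | 15 min |

| run | time / min | left-handed product / % | right-handed product / % |
|---|---|---|---|
| violet | 0.667 | 0 | 2 |
| violet | 1.00 | 5 | 2 |
| violet | 1.50 | 6 | 0 |
| violet | 2.50 | 9 | 6 |
| violet | 5.00 | 12 | 0 |
| violet | 8.00 | 21 | 10 |
| amber | 0.667 | 2 | 1 |
| amber | 2.00 | 9 | 2 |
| amber | 4.00 | 17 | 4 |
| amber | 6.00 | 18 | 9 |
| amber | 8.00 | 26 | 13 |
| amber | 10.0 | 24 | 15 |

(standard deviation of a reading: 2 percentage points)

- free catalyst is single-handed; left-handed substrate and right-handed substrate are mirror images of each other, charged as a racemate, each of them at the stated concentration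
- the numbers in the tables scatter with a standard deviation of 2 percentage points
- an excess is the difference of the two amounts in percent of their sum
- an excess is below zero if the other one leads

- excess of left-handed product over right-handed product in the product at 1.5 min
- excess of left-handed product over right-handed product in the product at 15 min
- part of the left-handed substrate and right-handed substrate charged together that has reacted at 15 min

I read the two product columns against each other, row by row. From 1.00 min on, the left-handed column of violet stood above the right-handed one. The last row of violet, at 8.00 min, adds up to 31.0%, which by the balance leaves 84.5% of the partner. The last row of amber, at 10.0 min, adds up to 39.0%, which leaves 80.5%. These rest on readings, each with a scatter of 2 percentage points. From them I took c partner as roughly steady in both runs after the feed.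

The forecast gave an excess of 55% at 1.5 min, then 34% and a reacted share of 43% at 15 min, and said that “selectivity erodes somewhat beyond simple depletion”. Put into my balance, that reacted share meant 78.5% of the partner left in the flask at 15 min.

The flask gave 85.6% at 1.5 min, then 16.0% and 47.0% reacted at 15 min.

    left-handed product ⇌ right-handed product (k = 0.140 min⁻¹)
    partner + free catalyst + left-handed substrate → free catalyst + left-handed product (k = 4600 M⁻² min⁻¹)
    precatalyst → racemization catalyst (k = 0.190 min⁻¹)
    left-handed substrate + racemization catalyst ⇌ right-handed substrate + racemization catalyst, rate k4*[racemization catalyst]*[left-handed substrate] forward; the back reaction follows from the equilibrium constant (k = 55.0 M⁻¹ min⁻¹)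
    2 free catalyst ⇌ resting dimer, settled at all times (K = 1000 M⁻¹)
    partner + free catalyst + right-handed substrate → free catalyst + right-handed product (k = 37.0 M⁻² min⁻¹)

The reacted share of the flask stood near the forecast, but the excess parted from it at both times. It fell from 85.6% to 16.0%, and the relaxation half-life of the two products by their interconversion, 2.48 min, is short against 15 min. In the flask the balance gives 76.5% of the partner left at 15 min, while left-handed substrate stood lower, at 31% of its charge. The neighbouring flask with 0.20 M of partner has a cover of 5.00. Its reacted share of 63.6% gives 87.3% of its partner left, and its excess at 15 min was 11.2%.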